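## Retrosynthetic overview

1. Target ⇒ (global desilylation) ⇒ cut the C(sp3)–C(sp2) bond between the ring B lateral carbon and the trisubstituted alkene: a nickel-catalysed enantioconvergent reductive coupling of a ring B lateral chloride with an alkenyl bromide.
2. Alkenyl bromide ⇒ cut the CH(Me)–CH(O) bond next to ring A: a metal-free silylium–IDPi lateral Mukaiyama aldol of a pyrone-derived silyl dienol ether with an α-methyl-β-silyloxy aldehyde.
3. That aldehyde ⇒ IDPi-catalysed syn aldol of a propanal enol silane with (E)-3-bromo-2-methylacrolein (from propargyl alcohol).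
4. Ring B chloride ⇒ lateral chlorination ⇒ the same lateral Mukaiyama aldol of the silyl dienol ether with propanal, which sets the first stereocentres.
5. Rings: one γ-pyrone (3-pentanone + propionic anhydride) is made first and serves as both ring A and ring B; no ring is formed later.

Target name used for locants: 2-[(2R,3E,5R,6S,7S,8S)-8-(6-ethyl-3,5-dimethyl-4-oxo-4H-pyran-2-yl)-5,7-dihydroxy-4,6-dimethylnon-3-en-2-yl]-6-[(2R,3R)-3-hydroxypentan-2-yl]-3,5-dimethyl-4H-pyran-4-one. Ring A is the pyrone carrying the ethyl group, ring B the pyrone carrying the hydroxypentyl chain. C2–C8 are nonene chain atoms; C2'/C3' are the side-chain atoms on ring B.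

Assumption: the absolute sense of induction of any chiral catalyst of stated configuration is taken as written and would be confirmed on the first run, with the antipode used if needed. For the others, whichever enantiomer gives the drawn product is meant, and the first run would identify it. IDPi means a BINOL-derived imidodiphosphorimidate Brønsted acid (two 3,3'-diaryl-BINOL phosphoryl units bridged by nitrogen, P=N–SO2CF3 groups).

## Route

Step 1
Reactants: 1 pentan-3-one; 2 propionic anhydride
Product: 3 2,6-diethyl-3,5-dimethyl-4H-pyran-4-one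
Conditions: polyphosphoric acid, neat, 95 °C; ice, aq. NaOH work-up, distil
Reagents that add atoms: none
Why: Acid-mediated double C-acylation of the ketone to the 1,3,5-triketone and cyclodehydration (polyphosphoric acid γ-pyrone synthesis) gives the symmetrical pyrone that serves as ring A and ring B; no stereocentre.

Step 2
Reactants: 3 2,6-diethyl-3,5-dimethyl-4H-pyran-4-one
Product: 4 triethyl{[(2Z)-6-ethyl-2-ethylidene-3,5-dimethyl-2H-pyran-4-yl]oxy}silane
Conditions: Et3SiOTf (1.05 equiv), Et3N (1.5 equiv), Et2O, −78 → 0 °C; pentane, filter under Ar, Kugelrohr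
Reagents that add atoms: triethylsilyl trifluoromethanesulfonate, CC[Si](CC)(CC)OS(=O)(=O)C(F)(F)F
Why: Soft enolisation: O-silylation gives a 4-silyloxypyrylium ion whose lateral CH2 is acidic enough for Et3N, and A(1,3) strain with the 3-methyl group places the ethylidene methyl cis to the ring oxygen (Z); no stereocentre.

Step 3
Reactants: 4 silyl dienol ether; 5 propanal (1.5 equiv)
Product: 6 2-ethyl-3,5-dimethyl-6-[(2R,3R)-3-(triethylsilyloxy)pentan-2-yl]-4H-pyran-4-one
Conditions: IDPi (2 mol%) as the single enantiomer that gives (2R,3R)-6, toluene, −60 °C, 48 h; Et3N quench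
Reagents that add atoms: none
Why: Proposed new method: a silylium–IDPi ion pair (formed from 4 and the acid) activates propanal, and attack by the exocyclic carbon of 4 is the only pathway that regenerates an aromatic 4-silyloxypyrylium ion, which passes its Et3Si group on so that the aldolate is released as its TES ether; the confined chiral anion controls the aldehyde face, and an open transition state (aldehyde ethyl group away from the tetrasubstituted pyran ring, silylated oxygen beside the ethylidene H and not its methyl) gives the anti (2R,3R) pair C2'/C3'; closest known reaction type: disulfonimide- or IDPi-catalysed vinylogous Mukaiyama aldol of silyl dienolates.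

Step 4
Reactants: 6 ring B silyl ether
Product: 8 2-(1-chloroethyl)-3,5-dimethyl-6-[(2R,3R)-3-(triethylsilyloxy)pentan-2-yl]-4H-pyran-4-one (both epimers at the CHCl carbon), via lithium dienolate 7 (not isolated)
Conditions: LiN(iPr)2 (1.1 equiv, commercial solution), THF, −78 °C, 20 min; cannulate into C2Cl6 (1.5 equiv), THF, −78 °C
Reagents that add atoms: hexachloroethane, ClC(Cl)(Cl)C(Cl)(Cl)Cl
Why: Kinetic lateral (vinylogous) deprotonation occurs at the unhindered CH2 of the remaining ethyl group and not at the tertiary C2'–H, and the dienolate is chlorinated at carbon (electrophilic halogenation); the new C–Cl centre is left unselective because step 10 is stereoconvergent.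

Step 5
Reactants: 9 prop-2-yn-1-ol
Product: 11 (2E)-3-bromo-2-methylprop-2-en-1-ol, via alkenylalane 10 (not isolated)
Conditions: AlMe3 (3 equiv), Cp2ZrCl2 (0.25 equiv), CH2Cl2, 0 °C → rt, 16 h; N-bromosuccinimide, THF, −30 → 0 °C; aq. K2CO3
Reagents that add atoms: trimethylaluminium, C[Al](C)C; N-bromosuccinimide, O=C1CCC(=O)N1Br
Why: Negishi zirconium-catalysed carboalumination adds Me and Al syn across the alkyne with Al on the terminal carbon, and brominolysis of the C–Al bond proceeds with retention, fixing the E trisubstituted alkene.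

Step 6
Reactants: 11 (2E)-3-bromo-2-methylprop-2-en-1-ol
Product: 12 (2E)-3-bromo-2-methylprop-2-enal
Conditions: MnO2 (15 equiv), CH2Cl2, rt; filter, use as a dried solution (volatile)
Reagents that add atoms: none
Why: Chemoselective allylic alcohol oxidation with MnO2 leaves the vinyl bromide and the alkene geometry untouched.

Step 7
Reactants: 5 propanal
Product: 13 triethyl[(1Z)-prop-1-en-1-yloxy]silane
Conditions: Et3SiOTf, Et3N, Et2O, 0 °C → rt; pentane, filter, fractional distillation (Z major)
Reagents that add atoms: triethylsilyl trifluoromethanesulfonate, CC[Si](CC)(CC)OS(=O)(=O)C(F)(F)F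
Why: Soft enolisation and O-silylation of the aldehyde (silyl enol ether formation) gives mainly the Z isomer, the geometry used in the aldol.

Step 8
Reactants: 12 (2E)-3-bromo-2-methylprop-2-enal; 13 propanal enol silane (1.2 equiv)
Product: 14 (2R,3R,4E)-5-bromo-2,4-dimethyl-3-(triethylsilyloxy)pent-4-enal
Conditions: syn-selective confined IDPi (1 mol%), toluene, −78 °C; Et3N quench
Reagents that add atoms: none
Why: IDPi-catalysed (silylium counteranion-directed) Mukaiyama aldol of a propionaldehyde enol silane: the confined acid permits only a single aldolisation and sets C5 and C6 as the syn (2R,3R) pair under catalyst control, with the silyl group transferred to the new hydroxyl.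

Step 9
Reactants: 4 silyl dienol ether (1.2 equiv); 14 aldehyde
Product: 15 2-[(2S,3S,4S,5R,6E)-7-bromo-4,6-dimethyl-3,5-bis(triethylsilyloxy)hept-6-en-2-yl]-6-ethyl-3,5-dimethyl-4H-pyran-4-one
Conditions: the matched enantiomer of IDPi (antipode of the step 3 catalyst, 3 mol%), toluene, −60 → −40 °C; Et3N quench
Reagents that add atoms: none
Why: Proposed new method: second use of the lateral silylium–IDPi Mukaiyama aldol of step 3, now with the antipodal catalyst; the anti C7/C8 relationship comes from the same open transition state, and the catalyst-preferred aldehyde face is also the Felkin face of the α-methyl aldehyde 14 (C7–O syn to C6–Me), so the addition is matched and gives 7S,8S; closest known reaction type: IDPi-catalysed vinylogous Mukaiyama aldol of silyl dienolates.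

Step 10
Reactants: 8 ring B chloride (1.0 equiv); 15 alkenyl bromide (1.0 equiv)
Product: 16 2-[(2R,3E,5R,6S,7S,8S)-8-(6-ethyl-3,5-dimethyl-4-oxo-4H-pyran-2-yl)-4,6-dimethyl-5,7-bis(triethylsilyloxy)non-3-en-2-yl]-3,5-dimethyl-6-[(2R,3R)-3-(triethylsilyloxy)pentan-2-yl]-4H-pyran-4-one
Conditions: NiCl2(dme) (10 mol%), chiral cyclopropylidene-bridged indane-fused bis(oxazoline) (12 mol%), Mn powder (3 equiv), NaI (0.5 equiv), DMA, 0 °C
Reagents that add atoms: none
Why: Nickel-catalysed enantioconvergent reductive cross-electrophile coupling (secondary benzylic-type chloride with an alkenyl bromide): both epimers of 8 give the same pyrone-stabilised radical, which is captured by the chiral bis(oxazoline)–alkenylnickel species, so C2 is set as R by the ligand with the E alkene retained, and the non-basic medium does not epimerise the acidic C2–H.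

Step 11
Reactants: 16 tris(triethylsilyl) ether
Product: 17 CNP0408419.8 (target)
Conditions: HF·pyridine, pyridine, THF, 0 °C → rt
Reagents that add atoms: none
Why: Buffered HF·pyridine cleaves the three secondary TES ethers (fluoride-mediated desilylation) without base, so no stereocentre, in particular the acidic C2, is touched.

## Compound list

1 | pentan-3-one | CCC(=O)CC | starting material
2 | propionic anhydride | CCC(=O)OC(=O)CC | starting material
3 | 2,6-diethyl-3,5-dimethyl-4H-pyran-4-one | CCc1oc(CC)c(C)c(=O)c1C | intermediate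
4 | triethyl{[(2Z)-6-ethyl-2-ethylidene-3,5-dimethyl-2H-pyran-4-yl]oxy}silane | C/C=C1\OC(CC)=C(C)C(O[Si](CC)(CC)CC)=C1C | intermediate
5 | propanal | CCC=O | starting material
6 | 2-ethyl-3,5-dimethyl-6-[(2R,3R)-3-(triethylsilyloxy)pentan-2-yl]-4H-pyran-4-one | CCc1oc([C@H](C)[C@H](O[Si](CC)(CC)CC)CC)c(C)c(=O)c1C | intermediate
7 | lithium (2Z)-2-ethylidene-3,5-dimethyl-6-[(2R,3R)-3-(triethylsilyloxy)pentan-2-yl]-2H-pyran-4-olate | C/C=C1\OC([C@H](C)[C@H](O[Si](CC)(CC)CC)CC)=C(C)C([O-])=C1C.[Li+] | intermediate (not isolated)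
8 | 2-(1-chloroethyl)-3,5-dimethyl-6-[(2R,3R)-3-(triethylsilyloxy)pentan-2-yl]-4H-pyran-4-one, both epimers at CHCl | CC(Cl)c1oc([C@H](C)[C@H](O[Si](CC)(CC)CC)CC)c(C)c(=O)c1C | intermediate
9 | prop-2-yn-1-ol | C#CCO | starting material
10 | dimethylaluminium (2E)-3-(dimethylalumanyl)-2-methylprop-2-en-1-olate | C[Al](C)OC/C(C)=C/[Al](C)C | intermediate (not isolated)
11 | (2E)-3-bromo-2-methylprop-2-en-1-ol | OC/C(C)=C/Br | intermediate
12 | (2E)-3-bromo-2-methylprop-2-enal | O=C/C(C)=C/Br | intermediate
13 | triethyl[(1Z)-prop-1-en-1-yloxy]silane | C/C=C\O[Si](CC)(CC)CC | intermediate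
14 | (2R,3R,4E)-5-bromo-2,4-dimethyl-3-(triethylsilyloxy)pent-4-enal | O=C[C@H](C)[C@@H](O[Si](CC)(CC)CC)/C(C)=C/Br | intermediate
15 | 2-[(2S,3S,4S,5R,6E)-7-bromo-4,6-dimethyl-3,5-bis(triethylsilyloxy)hept-6-en-2-yl]-6-ethyl-3,5-dimethyl-4H-pyran-4-one | CCc1oc([C@@H](C)[C@@H](O[Si](CC)(CC)CC)[C@H](C)[C@@H](O[Si](CC)(CC)CC)/C(C)=C/Br)c(C)c(=O)c1C | intermediate
16 | tris(triethylsilyl) ether of the target (name as in step 10) | CCc1oc([C@@H](C)[C@@H](O[Si](CC)(CC)CC)[C@H](C)[C@@H](O[Si](CC)(CC)CC)/C(C)=C/[C@@H](C)c2oc([C@H](C)[C@H](O[Si](CC)(CC)CC)CC)c(C)c(=O)c2C)c(C)c(=O)c1C | intermediate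
17 | CNP0408419.8, 2-[(2R,3E,5R,6S,7S,8S)-8-(6-ethyl-3,5-dimethyl-4-oxo-4H-pyran-2-yl)-5,7-dihydroxy-4,6-dimethylnon-3-en-2-yl]-6-[(2R,3R)-3-hydroxypentan-2-yl]-3,5-dimethyl-4H-pyran-4-one | CCc1oc([C@@H](C)[C@@H](O)[C@H](C)[C@@H](O)/C(C)=C/[C@@H](C)c2oc([C@H](C)[C@H](O)CC)c(C)c(=O)c2C)c(C)c(=O)c1C | target

## Step count and risks

Total: 11 steps. Longest linear sequence: 6 steps (5, 6, 8, 9, 10, 11 from propargyl alcohol; equally 1, 2, 3, 4, 10, 11 from pentan-3-one).

**Step 3 (proposed new lateral Mukaiyama aldol).** Risks: the pyrone oxygen is far more basic than an aldehyde, so the silyl group may rest on the product and slow turnover; the anti/syn ratio and ee are unproven. Fallback with known chemistry, setting out from propanal 5 and coming back at 6: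
- D-proline-catalysed self-aldol of propanal gives (2R,3R)-3-hydroxy-2-methylpentanal F1.
- Et3SiCl/imidazole gives (2R,3R)-2-methyl-3-(triethylsilyloxy)pentanal F2.
- Commercial 4-methylheptane-3,5-dione is converted with two equivalents of LiN(iPr)2 into dilithium 4-methylhepta-2,4-diene-3,5-diolate F3, which adds to F2 to give (8S,9R)-7-hydroxy-4,6,8-trimethyl-9-(triethylsilyloxy)undecane-3,5-dione F4 (mixture at the other centres).
- Dess–Martin oxidation gives (8R,9R)-4,6,8-trimethyl-9-(triethylsilyloxy)undecane-3,5,7-trione F5.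
- Neutral cyclodehydration with PPh3/CCl4 closes the pyrone and delivers 6.

**Step 9 (second use of the new method on a hindered chiral aldehyde).** Risks: the α-branched, β-silyloxy aldehyde may be too large for the confined catalyst; stereocontrol at C8 is unproven. Fallback setting out from 3 and 14 and coming back at 15:
- Lateral lithiation of 3 with LiN(SiMe3)2 in THF at −78 °C gives lithium (2Z)-6-ethyl-2-ethylidene-3,5-dimethyl-2H-pyran-4-olate F6.
- Addition of F6 to 14 under substrate (Felkin) control gives 2-[(2S,3S,4S,5R,6E)-7-bromo-3-hydroxy-4,6-dimethyl-5-(triethylsilyloxy)hept-6-en-2-yl]-6-ethyl-3,5-dimethyl-4H-pyran-4-one F7, separated from its C8 epimer by chromatography.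
- Et3SiOTf/2,6-lutidine silylation gives 15.

**Step 10 (nickel reductive coupling of two advanced fragments).** Risks: the pyronyl-ethyl chloride and the hindered trisubstituted alkenyl bromide are outside the demonstrated substrate range; homocoupling or loss of HCl from 8 may compete. Fallback setting out from 6 and 15 and coming back at 16, switching to a nucleophile–electrophile radical coupling:
- 6 is lithiated to 7 and quenched with 1,2-dibromotetrachloroethane to give 2-(1-bromoethyl)-3,5-dimethyl-6-[(2R,3R)-3-(triethylsilyloxy)pentan-2-yl]-4H-pyran-4-one F8 (both epimers).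
- 15 is borylated (B2pin2, PdCl2(PPh3)2, PPh3, KOPh, toluene, 50 °C) to 2-ethyl-3,5-dimethyl-6-[(2S,3S,4S,5R,6E)-4,6-dimethyl-7-(4,4,5,5-tetramethyl-1,3,2-dioxaborolan-2-yl)-3,5-bis(triethylsilyloxy)hept-6-en-2-yl]-4H-pyran-4-one F9.
- F8 and F9 are joined by copper-catalysed enantioconvergent radical C(sp3)–C(sp2) coupling (CuI, chiral cinchona-derived anionic N,N,P ligand, Cs2CO3, trace water) to give 16.

Further compounds
F1 | step 3 | (2R,3R)-3-hydroxy-2-methylpentanal | O=C[C@H](C)[C@H](O)CC
F2 | step 3 | (2R,3R)-2-methyl-3-(triethylsilyloxy)pentanal | O=C[C@H](C)[C@H](O[Si](CC)(CC)CC)CC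
F3 | step 3 | dilithium 4-methylhepta-2,4-diene-3,5-diolate | CC=C([O-])C(C)=C([O-])CC.[Li+].[Li+]
F4 | step 3 | (8S,9R)-7-hydroxy-4,6,8-trimethyl-9-(triethylsilyloxy)undecane-3,5-dione | CCC(=O)C(C)C(=O)C(C)C(O)[C@H](C)[C@H](O[Si](CC)(CC)CC)CC
F5 | step 3 | (8R,9R)-4,6,8-trimethyl-9-(triethylsilyloxy)undecane-3,5,7-trione | CCC(=O)C(C)C(=O)C(C)C(=O)[C@H](C)[C@H](O[Si](CC)(CC)CC)CC
F6 | step 9 | lithium (2Z)-6-ethyl-2-ethylidene-3,5-dimethyl-2H-pyran-4-olate | C/C=C1\OC(CC)=C(C)C([O-])=C1C.[Li+]
F7 | step 9 | 2-[(2S,3S,4S,5R,6E)-7-bromo-3-hydroxy-4,6-dimethyl-5-(triethylsilyloxy)hept-6-en-2-yl]-6-ethyl-3,5-dimethyl-4H-pyran-4-one | CCc1oc([C@@H](C)[C@@H](O)[C@H](C)[C@@H](O[Si](CC)(CC)CC)/C(C)=C/Br)c(C)c(=O)c1C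
F8 | step 10 | 2-(1-bromoethyl)-3,5-dimethyl-6-[(2R,3R)-3-(triethylsilyloxy)pentan-2-yl]-4H-pyran-4-one | CC(Br)c1oc([C@H](C)[C@H](O[Si](CC)(CC)CC)CC)c(C)c(=O)c1C
F9 | step 10 | 2-ethyl-3,5-dimethyl-6-[(2S,3S,4S,5R,6E)-4,6-dimethyl-7-(4,4,5,5-tetramethyl-1,3,2-dioxaborolan-2-yl)-3,5-bis(triethylsilyloxy)hept-6-en-2-yl]-4H-pyran-4-one | CCc1oc([C@@H](C)[C@@H](O[Si](CC)(CC)CC)[C@H](C)[C@@H](O[Si](CC)(CC)CC)/C(C)=C/B2OC(C)(C)C(C)(C)O2)c(C)c(=O)c1C
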